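**Plan**
- Retrosynthesis: the dihydropyran is opened at O–C8 by the reverse of a 1,3-shift (carbon to oxygen), giving a spiro-cyclobutane in which C8 is bonded to T2, the triketone carbon between two C=O. That four-membered ring is cut by retro-[2+2] (C13–C1′ and C8–T2) into dienol 2 and alkylidene triketone 5. 5 goes back to syncarpic acid and isovaleraldehyde, and 2 to (−)-caryophyllene oxide.
- Forward: the bicyclo[7.2.0] caryophyllane core is bought. Epoxide to allylic alcohol, then Knoevenagel, then a [2+2] photocycloaddition builds the four-membered carbocycle (C8, C13, C1′, T2). Ring expansion then turns it into the six-membered O-heterocycle (O, C8, C13, C1′, T2, T1) fused to the trione ring.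
- Enabling feature: in the cyclobutane the C8–T2 bond joins a tertiary alkyl carbon to the central carbon of a 1,3-dicarbonyl unit, and the carbonyl oxygen on T1 sits 1,3 to C8. Heterolysis and O-recombination therefore exchange the strained 4-ring for the 6-ring enol ether.
- Stereochemistry: C1, C9 and C5 come from (−)-caryophyllene oxide (the C5–O bond is never broken). The 3Z alkene comes from the syn-elimination. C1′ is set in the [2+2] step without reliable control, so the epimers are separated. Spiro C8 is set by face-selective O-capture in the ring expansion.

Key step: step 4

Remark: syncarpic acid (3) is taken as a catalogue compound; caryophyllane numbering is used (C13 = exocyclic CH2, C1′ = isobutyl-bearing carbon, T1/T2 = triketone carbonyl carbon / carbon between the carbonyls).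

**Step 1**
Reactants: 1 (−)-caryophyllene oxide, (1R,4R,5R,9S)-4,5-epoxycaryophyll-8(13)-ene
Product: 2 (1R,3Z,5R,9S)-caryophylla-3,8(13)-dien-5-ol
Conditions: Et2AlCl + LiTMP (4 equiv each, premixed), PhMe, 0 °C; aq. Rochelle salt
Reagents that add atoms: none
Why: Epoxide-to-allylic-alcohol isomerisation by a bulky aluminium amide (syn-β-elimination through an O–Al–N array) should remove the ring proton H-3, which lies cis to H-5, in preference to a C12 methyl proton; the C5–O bond is untouched so C5 stays R, the new C3=C4 bond closes cis (Z) in the nine-membered ring, and the 8(13)-alkene and the trans-fused cyclobutane are inert to the non-acidic reagent.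

**Step 2**
Reactants: 3 syncarpic acid (2,2,4,4-tetramethylcyclohexane-1,3,5-trione); 4 isovaleraldehyde (3-methylbutanal)
Product: 5 2,2,4,4-tetramethyl-6-(3-methylbutylidene)cyclohexane-1,3,5-trione
Conditions: L-proline (10 mol %), 4 Å MS, CH2Cl2, rt
Reagents that add atoms: none
Why: Amine-catalysed Knoevenagel condensation of the strongly C–H acidic cyclic β-triketone with an aliphatic aldehyde; 3 is symmetric about its CH2 carbon, so 5 has no E/Z isomers and no stereocentre is formed.

**Step 3**
Reactants: 2 (1R,3Z,5R,9S)-caryophylla-3,8(13)-dien-5-ol; 5 2,2,4,4-tetramethyl-6-(3-methylbutylidene)cyclohexane-1,3,5-trione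
Product: 6 (1′R)-dispiro-cyclobutane (four-membered ring C8–C13H2–C1′H(isobutyl)–T2; C8 spiro to the 5-hydroxycaryophyll-3-ene ring, T2 spiro as C-2 of the 4,4,6,6-tetramethylcyclohexane-1,3,5-trione)
Conditions: 5 (2 equiv), thioxanthen-9-one (10 mol %), hν 405 nm, CH2Cl2, −40 °C
Reagents that add atoms: none
Why: Proposed new method: triplet energy transfer to the cross-conjugated enetrione 5 should give a twisted triplet whose localised β-carbon C1′ adds to the unsubstituted terminus C13 of the 1,1-disubstituted alkene, forming the most stabilised 1,4-biradical (tertiary C8 / tricarbonyl-stabilised T2), which after spin inversion collapses by C8–T2 bond formation to the head-to-head cyclobutane, the usual fate of 1,4-biradicals in sensitised intermolecular enone–alkene [2+2] photocycloadditions (closest known reaction type, known for 2-acyl enones and coumarin-3-carboxylates but not for exocyclic 2-alkylidene-1,3-diones); the low temperature suppresses the thermal hetero-Diels–Alder background, the more hindered trisubstituted ring alkene should not compete, C1′ is formed without reliable substrate control (the 1′R epimer is separated by chromatography at low temperature), and the configuration created at C8 (drawn S) does not matter because step 4 ionises that centre.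

**Step 4**
Reactants: 6 (1′R)-dispiro-cyclobutane
Product: 7 tomentodione O, (1R,3Z,5R,8S,9S,1′R)
Conditions: Yb(OTf)3 (5 mol %), 2,6-di-tert-butylpyridine (10 mol %), CH2Cl2, −20 °C → rt
Reagents that add atoms: none
Why: Proposed new method: Yb(III) chelates the 1,3-dicarbonyl unit and assists heterolysis of the strained C8–T2 cyclobutane bond (tertiary alkyl donor carbon; the T2 enolate is a carboxylate-like nucleofuge, parent acid pKa about 5), giving a zwitterion (C8 carbenium / triketone enolate) whose enolate oxygen on T1 then bonds to C8, a formal 1,3-shift of C8 from carbon to oxygen that converts the four-membered carbocycle into the six-membered cyclic enol ether and is driven by loss of cyclobutane strain and of the clash between two vicinal spiro quaternary carbons. The closest known reaction type is the Lewis-acid ring expansion of donor-substituted 2-acylcyclobutanes to 3,4-dihydro-2H-pyrans (the cyclobutane counterpart of the Cloke–Wilson rearrangement, also seen when kinetic [2+2] adducts of enones isomerise to formal [4+2] adducts), known for O-, N- and aryl donors but not for a purely alkyl donor. The pyran closes by O-alkylation of the enolate in a 6-(enolendo)-exo-trig mode onto the planar C8 cation, and no other ring is formed or opened. C8 is the only new stereocentre: the enolate oxygen should be delivered to the exposed face of the cation in the folded nine-membered ring, the face that also receives heterodienes and peracids at the 8(13)-alkene of caryophyllenes, which should give 8S; C1′ is a spectator and keeps its R configuration. The step needs O- rather than C-recombination (C-recombination only regenerates 6, whereas O–C8 bond formation is the thermodynamic sink) and must outrun proton loss from C7/C9 and transannular capture by the C5 hydroxyl; intramolecular delivery of the tethered enolate through a six-membered transition state at low temperature with only catalytic, buffered Lewis acid should secure this.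

**Compound list**
1 | (−)-caryophyllene oxide, (1R,4R,5R,9S)-4,5-epoxycaryophyll-8(13)-ene | C[C@@]12CC[C@@H]3[C@H](CC3(C)C)C(=C)CC[C@H]1O2 | starting material
2 | (1R,3Z,5R,9S)-caryophylla-3,8(13)-dien-5-ol | C/C1=C/C[C@@H]2[C@H](CC2(C)C)C(=C)CC[C@H]1O | intermediate
3 | syncarpic acid (2,2,4,4-tetramethylcyclohexane-1,3,5-trione) | CC1(C)C(=O)CC(=O)C(C)(C)C1=O | starting material
4 | isovaleraldehyde (3-methylbutanal) | CC(C)CC=O | starting material
5 | 2,2,4,4-tetramethyl-6-(3-methylbutylidene)cyclohexane-1,3,5-trione | CC(C)CC=C1C(=O)C(C)(C)C(=O)C(C)(C)C1=O | intermediate
6 | (1′R)-dispiro-cyclobutane: ring C8–C13H2–C1′H(isobutyl)–T2, C8 spiro to the (1R,3Z,5R,9S)-5-hydroxycaryophyll-3-ene ring, T2 spiro as C-2 of 4,4,6,6-tetramethylcyclohexane-1,3,5-trione | C/C1=C/C[C@@H]2[C@H](CC2(C)C)[C@]3(CC[C@H]1O)C[C@@H](CC(C)C)C34C(=O)C(C)(C)C(=O)C(C)(C)C4=O | intermediate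
7 | tomentodione O | C/C1=C/C[C@@H]2[C@H](CC2(C)C)[C@]2(CC[C@H]1O)C[C@@H](CC(C)C)C1=C(O2)C(C)(C)C(=O)C(C)(C)C1=O | target

Total steps: 4. Longest linear sequence: 3 (steps 1, 3, 4).

**Steps most likely to fail**

Step 3 (proposed new method). The triplet of the exocyclic enetrione may relax by twisting before it is trapped. The 1,4-biradical may also close through oxygen, transfer hydrogen, or close head-to-tail, so that little head-to-head cyclobutane accumulates. The fallback sets out from 2 and uses 5 in the thermal inverse-demand hetero-Diels–Alder reaction (toluene, 90 °C), the established way to fuse alkylidene β-triketones to the 8(13)-alkene of caryophyllenes. It forms C13–C1′ and O–C8 in one concerted step and comes back to the route at 7, with the C1′ epimer removed by chromatography; it makes no further compound (F0).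

Step 4 (proposed new method). After heterolysis, proton loss from C7/C9, transannular capture of the C8 cation by the C5 hydroxyl, or retro-Michael fragmentation of the zwitterion (which would scramble C1′) may outrun O-recombination. The fallback avoids a free cation and sets out from 2. Compounds 3, 4 and morpholine are condensed (EtOH, rt) to the Mannich base 2-[3-methyl-1-(morpholin-4-yl)butyl]-3-hydroxy-4,4,6,6-tetramethylcyclohex-2-ene-1,5-dione F1. Heating F1 with 2 (toluene, 100 °C) releases 5 slowly by retro-Mannich loss of the amine, and 2 traps it in a concerted hetero-Diels–Alder reaction. This comes back to the route at 7.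

Step 1. Competing removal of a C12 methyl proton gives the exocyclic 4(12)-ene alcohol, so 2 may be the minor and hard-to-separate regioisomer. The fallback sets out from 1 and corrects the regiochemistry through the enone:
- Lithium diethylamide (Et2O, reflux) deliberately gives (1R,5R,9S)-caryophylla-4(12),8(13)-dien-5-ol F2.
- Dess–Martin oxidation gives (1R,9S)-caryophylla-4(12),8(13)-dien-5-one F3.
- RhCl3·3H2O (cat., EtOH, 60 °C) should move the conjugated exocyclic C=C into the ring, giving (1R,3Z,9S)-caryophylla-3,8(13)-dien-5-one F4.
- CBS reduction, with the catalyst enantiomer chosen to give 5R, comes back to the route at 2.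

**Further compounds**
F0 | step 3 | none | none
F1 | step 4 | 2-[3-methyl-1-(morpholin-4-yl)butyl]-3-hydroxy-4,4,6,6-tetramethylcyclohex-2-ene-1,5-dione | CC(C)CC(N1CCOCC1)C1=C(O)C(C)(C)C(=O)C(C)(C)C1=O
F2 | step 1 | (1R,5R,9S)-caryophylla-4(12),8(13)-dien-5-ol | C=C1CC[C@@H]2[C@H](CC2(C)C)C(=C)CC[C@H]1O
F3 | step 1 | (1R,9S)-caryophylla-4(12),8(13)-dien-5-one | C=C1CC[C@@H]2[C@H](CC2(C)C)C(=C)CCC1=O
F4 | step 1 | (1R,3Z,9S)-caryophylla-3,8(13)-dien-5-one | C/C1=C/C[C@@H]2[C@H](CC2(C)C)C(=C)CCC1=O
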